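**Strategy**

The six-membered carbocycle is closed at its quaternary carbon: the bond between ring C-1 (bearing CH3 and the pyranone) and the neighbouring ring CH (C-6) is formed by a palladium-catalysed asymmetric intramolecular enolate alkenylation. The step exploits that C-1 lies between the pyranone C-2' position and ring C-2, which is a ketone in the precursor, so that C-1–H is doubly activated, while C-6 is an enol triflate. One operation closes the ring and sets the quaternary stereocentre. The precursor is an acyclic dienyl triflate ketone made by acylating the lithiated ethylpyranone with a ring-opened 4-methoxy-2-pyranone; the side chain then enters by Stork–Danheiser addition–transposition.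

Key step: step 9

Remark: carbocycle positions are numbered as in the target (C-1 quaternary, C-2 side-chain carbon, C-4 carbonyl, C-6 CH). Compounds 1, 2, 7, 17 and 19 are taken as commercial.
Remark: the sense of induction of the bisphosphine in step 9 cannot be predicted with certainty; the ligand antipode that gives the (R)-dienone 16 is to be used.
Remark: the Marshall propargylation in step 11 is taken to proceed with net inversion at the propargylic carbon (anti oxidative addition, syn SE2' addition).

**Pyranone 6**

Step 1
Reactants: 1 methyl 2-methyl-3-oxopentanoate; 2 N-methoxy-N-methylpropanamide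
Product: 4 methyl 2,4-dimethyl-3,5-dioxoheptanoate, via sodium lithium dianion 3 (not isolated)
Conditions: NaH, THF, 0 °C; n-BuLi, 0 °C; then 2, 0 °C → rt; aq. HCl
Reagents that add atoms: none
Why: γ-Acylation of a β-keto ester dianion (Claisen-type): the γ-carbanion is the more nucleophilic site and the Weinreb amide stops at the ketone; the new stereocentres do not matter because the product is enolised in step 2.

Step 2
Reactants: 4 methyl 2,4-dimethyl-3,5-dioxoheptanoate
Product: 5 6-ethyl-4-hydroxy-3,5-dimethyl-2H-pyran-2-one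
Conditions: DBU, toluene, 110 °C
Reagents that add atoms: none
Why: Base-mediated lactonisation of the 3,5-diketo ester through its 5-enolate oxygen onto the ester gives the aromatic 4-hydroxy-2-pyranone.

Step 3
Reactants: 5 6-ethyl-4-hydroxy-3,5-dimethyl-2H-pyran-2-one
Product: 6 2-ethyl-6-methoxy-3,5-dimethyl-4H-pyran-4-one
Conditions: MeOTf, CH2Cl2, rt; aq. NaHCO3
Reagents that add atoms: methyl trifluoromethanesulfonate, COS(=O)(=O)C(F)(F)F
Why: Under neutral conditions the hard methylating agent alkylates the lactone carbonyl oxygen, and loss of the 4-OH proton on work-up should give the 2-methoxy-4-pyranone (regioselective O-methylation of a 4-hydroxy-2-pyranone).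

**Dienyl triflate 13**

Step 4
Reactants: 1 methyl 2-methyl-3-oxopentanoate; 7 methyl formate
Product: 9 methyl 2,4-dimethyl-3,5-dioxopentanoate, via dilithium dianion 8 (not isolated)
Conditions: LiN(i-Pr)2 (2.2 equiv), THF, −78 → 0 °C; then 7, −78 → 0 °C; aq. HCl
Reagents that add atoms: none
Why: Two equivalents of the lithium amide convert the β-keto ester into its dilithium dianion, whose γ-carbon is formylated by the formate (Claisen-type acylation); the product is expected as its hydroxymethylene tautomer and its stereocentres are lost on lactonisation.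

Step 5
Reactants: 9 methyl 2,4-dimethyl-3,5-dioxopentanoate
Product: 10 4-hydroxy-3,5-dimethyl-2H-pyran-2-one
Conditions: DBU, toluene, 80 °C
Reagents that add atoms: none
Why: Lactonisation of the hydroxymethylene oxygen onto the methyl ester gives the 6-unsubstituted 4-hydroxy-2-pyranone.

Step 6
Reactants: 10 4-hydroxy-3,5-dimethyl-2H-pyran-2-one
Product: 11 4-methoxy-3,5-dimethyl-2H-pyran-2-one
Conditions: Me2SO4, K2CO3, acetone, reflux
Reagents that add atoms: dimethyl sulfate, COS(=O)(=O)OC
Why: Williamson methylation of the pyranone anion occurs at the 4-oxygen, the usual outcome under basic conditions, and leaves the lactone carbonyl for step 7.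

Step 7
Reactants: 11 4-methoxy-3,5-dimethyl-2H-pyran-2-one
Product: 13 (1Z,3E)-3-methoxy-5-[methoxy(methyl)amino]-2,4-dimethyl-5-oxopenta-1,3-dien-1-yl trifluoromethanesulfonate, via lithium dienolate 12 (not isolated)
Conditions: MeNH(OMe)·HCl, n-BuLi (2 equiv), THF, −78 °C; then 11, −78 °C; then N-(5-chloropyridin-2-yl)triflimide, −78 → −20 °C
Reagents that add atoms: N,O-dimethylhydroxylamine hydrochloride, CNOC.Cl; N-(5-chloropyridin-2-yl)bis(trifluoromethanesulfonyl)imide, O=S(=O)(N(c1ccc(Cl)cn1)S(=O)(=O)C(F)(F)F)C(F)(F)F
Why: Lactone aminolysis at the only acyl carbon (Weinreb amide formation) opens the enol lactone to the dienolate, whose oxygen is still cis to the methoxy-bearing carbon as in the ring (lithium can bridge the two oxygens); O-sulfonylation at low temperature (enol triflate formation) should trap this 1Z geometry, and the 3E geometry is likewise inherited from the ring.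

**Ring closure**

Step 8
Reactants: 6 2-ethyl-6-methoxy-3,5-dimethyl-4H-pyran-4-one; 13 the dienyl triflate Weinreb amide
Product: 15 (1Z,3E)-3-methoxy-6-(6-methoxy-3,5-dimethyl-4-oxo-4H-pyran-2-yl)-2,4-dimethyl-5-oxohepta-1,3-dien-1-yl trifluoromethanesulfonate (racemic at C-6 of the chain), via lithiated pyranone 14 (not isolated)
Conditions: 6, LiN(SiMe3)2, THF, −78 °C; then 13, −78 → −40 °C; aq. NH4Cl
Reagents that add atoms: none
Why: Lateral lithiation of the ethyl group gives a vinylogous enolate that is C-acylated by the Weinreb amide, whose chelated tetrahedral adduct prevents over-addition and keeps the acidic product from quenching the carbanion; the new α-stereocentre is formed as a racemate because it is erased by enolisation in step 9.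

Step 9
Reactants: 15 the dienyl triflate ketone
Product: 16 (6R)-3-methoxy-6-(6-methoxy-3,5-dimethyl-4-oxo-4H-pyran-2-yl)-2,4,6-trimethylcyclohexa-2,4-dien-1-one
Conditions: Pd2(dba)3 (2.5 mol %), the appropriate enantiomer of DIFLUORPHOS (6 mol %), K3PO4, toluene, 60 °C, exclusion of light
Reagents that add atoms: none
Why: Zerovalent palladium inserts into the C–OTf bond with retention of the Z geometry, so that the metal is held next to the ketone by the two cis double bonds; K3PO4 removes the C–H between the ketone and the pyranone, the only readily enolisable position, and C–C reductive elimination from the palladium enolate joins this carbon to the vinylic CH carbon. The closest known reaction type is the palladium-catalysed asymmetric α-arylation and α-alkenylation of α-branched ketones with aryl or alkenyl triflates and halides, which creates α-quaternary stereocentres. The six-membered ring is closed by reductive elimination from a seven-membered C-bound palladacycle, formally a 6-endo closure onto the alkenyl carbon. The quaternary stereocentre is controlled by the C2-symmetric bisphosphine, which differentiates the two enolate faces; the enolate is expected to react as the isomer with the pyranone cis to the enolate oxygen (smaller methyl group toward the diene), so that one geometry meets the chiral pocket. The step needs C- over O-alkenylation and reductive elimination faster than β-hydride loss from the α-methyl group, both favoured by the electron-poor chelating ligand. The metal-free thermal 6π closure of the trienolate, which carries a disubstituted terminus, is expected to be slow at 60 °C, so little racemic background is anticipated.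

**Side chain**

Step 10
Reactants: 17 (R)-but-3-yn-2-ol
Product: 18 (R)-but-3-yn-2-yl methanesulfonate
Conditions: MsCl, Et3N, CH2Cl2, −78 → 0 °C
Reagents that add atoms: methanesulfonyl chloride, CS(=O)(=O)Cl
Why: O-Sulfonylation leaves the C–O bond and hence the configuration untouched.

Step 11
Reactants: 18 (R)-but-3-yn-2-yl methanesulfonate; 19 propanal
Product: 21 (3R,4S)-4-methylhex-5-yn-3-ol, via allenylzinc reagent 20 (not isolated)
Conditions: Pd(OAc)2 (5 mol %), PPh3 (5 mol %), Et2Zn, THF, −78 → −20 °C; aq. NH4Cl
Reagents that add atoms: none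
Why: Marshall propargylation: zerovalent palladium displaces the mesylate anti (SN2'), transmetalation gives the (aS)-allenylzinc, and its SE2' addition to the aldehyde through a cyclic transition state should set the methyl-bearing carbon as S (net inversion) and the carbinol anti to it; the carbinol configuration is immaterial because it is oxidised in step 16.

Step 12
Reactants: 21 (3R,4S)-4-methylhex-5-yn-3-ol
Product: 22 triethyl{[(3R,4S)-4-methylhex-5-yn-3-yl]oxy}silane
Conditions: Et3SiCl, imidazole, DMF, 0 °C → rt
Reagents that add atoms: chlorotriethylsilane, CC[Si](Cl)(CC)CC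
Why: Standard silylation of a secondary alcohol; the triethylsilyl ether survives organolithium reagents and is removed by the dilute acid of step 15.

Step 13
Reactants: 22 the terminal alkyne
Product: 24 triethyl{[(3R,4S)-4-methylhept-5-yn-3-yl]oxy}silane, via lithium acetylide 23 (not isolated)
Conditions: n-BuLi, THF, −78 °C; MeI, −78 °C → rt
Reagents that add atoms: iodomethane, CI
Why: Deprotonation of the terminal alkyne and SN2 methylation of the acetylide; the propargylic stereocentre is not acidic under these conditions.

Step 14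
Reactants: 24 the methyl alkyne
Product: 26 triethyl{[(3R,4S,5E)-6-iodo-4-methylhept-5-en-3-yl]oxy}silane, via alkenylzirconocene 25 (not isolated)
Conditions: Cp2Zr(H)Cl (excess), THF, 50 °C; then I2, 0 °C
Reagents that add atoms: iodine, II
Why: syn-Hydrozirconation; with excess hydride the alkenylzirconium isomers equilibrate to the one with zirconium on the methyl-bearing carbon, remote from the branched centre, and iodinolysis with retention should give the E iodide.

**Union and end game**

Step 15
Reactants: 26 the alkenyl iodide; 16 the (6R)-dienone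
Product: 30 2-[(1S)-2-[(2E,4S,5R)-5-hydroxy-4-methylhept-2-en-2-yl]-1,3,5-trimethyl-4-oxocyclohexa-2,5-dien-1-yl]-6-methoxy-3,5-dimethyl-4H-pyran-4-one, via alkenyllithium 27 (not isolated), via alkenylcerium dichloride 28 (not isolated), via tertiary dienol adduct 29 (not isolated)
Conditions: 26, t-BuLi (2 equiv), Et2O, −78 °C; CeCl3, THF, −78 °C; then 16, −78 → −40 °C; then 1 M aq. HCl, THF, 0 °C → rt
Reagents that add atoms: water, O
Why: Iodine–lithium exchange with retention, transmetalation to the alkenylcerium dichloride and 1,2-addition to the vinylogous-ester carbonyl (the pyranone carbonyl is a doubly vinylogous ester flanked by two methyl groups), then acid-induced Stork–Danheiser transposition should give the cross-conjugated dienone and cleave the silyl ether; no stereocentre is formed or touched, the carbinol carbon of the adduct becoming sp2.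

Step 16
Reactants: 30 the dienone alcohol
Product: 31 2-methoxy-3,5-dimethyl-6-[(1S)-1,3,5-trimethyl-2-[(2E,4S)-4-methyl-5-oxohept-2-en-2-yl]-4-oxocyclohexa-2,5-dien-1-yl]-4H-pyran-4-one
Conditions: Dess–Martin periodinane, NaHCO3, CH2Cl2, 0 °C
Reagents that add atoms: none
Why: Dess–Martin oxidation under buffered, non-basic conditions should convert the secondary alcohol into the ethyl ketone without enolising the adjacent β,γ-unsaturated α-methyl stereocentre.

**Compound list**

1 | methyl 2-methyl-3-oxopentanoate | CCC(=O)C(C)C(=O)OC | starting material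
2 | N-methoxy-N-methylpropanamide | CCC(=O)N(C)OC | starting material
3 | sodium lithium dianion of 1 (not isolated) | CC=C([O-])C(C)=C([O-])OC.[Na+].[Li+] | intermediate
4 | methyl 2,4-dimethyl-3,5-dioxoheptanoate | CCC(=O)C(C)C(=O)C(C)C(=O)OC | intermediate
5 | 6-ethyl-4-hydroxy-3,5-dimethyl-2H-pyran-2-one | CCc1oc(=O)c(C)c(O)c1C | intermediate
6 | 2-ethyl-6-methoxy-3,5-dimethyl-4H-pyran-4-one | CCc1oc(OC)c(C)c(=O)c1C | intermediate
7 | methyl formate | COC=O | starting material
8 | dilithium dianion of 1 (not isolated) | CC=C([O-])C(C)=C([O-])OC.[Li+].[Li+] | intermediate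
9 | methyl 2,4-dimethyl-3,5-dioxopentanoate | O=CC(C)C(=O)C(C)C(=O)OC | intermediate
10 | 4-hydroxy-3,5-dimethyl-2H-pyran-2-one | Cc1coc(=O)c(C)c1O | intermediate
11 | 4-methoxy-3,5-dimethyl-2H-pyran-2-one | COc1c(C)coc(=O)c1C | intermediate
12 | lithium (1Z,3E)-3-methoxy-5-[methoxy(methyl)amino]-2,4-dimethyl-5-oxopenta-1,3-dien-1-olate (not isolated) | CON(C)C(=O)/C(C)=C(OC)\C(C)=C/[O-].[Li+] | intermediate
13 | (1Z,3E)-3-methoxy-5-[methoxy(methyl)amino]-2,4-dimethyl-5-oxopenta-1,3-dien-1-yl trifluoromethanesulfonate | CON(C)C(=O)/C(C)=C(OC)\C(C)=C/OS(=O)(=O)C(F)(F)F | intermediate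
14 | lithiated 6, carbanion at the ethyl CH (not isolated) | C[CH-]c1oc(OC)c(C)c(=O)c1C.[Li+] | intermediate
15 | (1Z,3E)-3-methoxy-6-(6-methoxy-3,5-dimethyl-4-oxo-4H-pyran-2-yl)-2,4-dimethyl-5-oxohepta-1,3-dien-1-yl trifluoromethanesulfonate, racemic at C-6 | COc1oc(C(C)C(=O)/C(C)=C(OC)\C(C)=C/OS(=O)(=O)C(F)(F)F)c(C)c(=O)c1C | intermediate
16 | (6R)-3-methoxy-6-(6-methoxy-3,5-dimethyl-4-oxo-4H-pyran-2-yl)-2,4,6-trimethylcyclohexa-2,4-dien-1-one | O=C1C(C)=C(OC)C(C)=C[C@]1(C)c1oc(OC)c(C)c(=O)c1C | intermediate
17 | (R)-but-3-yn-2-ol | C[C@@H](O)C#C | starting material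
18 | (R)-but-3-yn-2-yl methanesulfonate | C[C@@H](OS(C)(=O)=O)C#C | intermediate
19 | propanal | CCC=O | starting material
20 | ethyl[(aS)-buta-1,2-dien-1-yl]zinc (not isolated) | CC[Zn]C([H])=[C@@]=C([H])C | intermediate
21 | (3R,4S)-4-methylhex-5-yn-3-ol | CC[C@@H](O)[C@@H](C)C#C | intermediate
22 | triethyl{[(3R,4S)-4-methylhex-5-yn-3-yl]oxy}silane | CC[C@@H](O[Si](CC)(CC)CC)[C@@H](C)C#C | intermediate
23 | lithium acetylide of 22 (not isolated) | CC[C@@H](O[Si](CC)(CC)CC)[C@@H](C)C#C[Li] | intermediate
24 | triethyl{[(3R,4S)-4-methylhept-5-yn-3-yl]oxy}silane | CC[C@@H](O[Si](CC)(CC)CC)[C@@H](C)C#CC | intermediate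
25 | chlorobis(cyclopentadienyl)[(2E,4S,5R)-4-methyl-5-(triethylsilyloxy)hept-2-en-2-yl]zirconium (not isolated) | CC[C@@H](O[Si](CC)(CC)CC)[C@@H](C)/C=C(\C)[Zr](Cl)(C1C=CC=C1)C1C=CC=C1 | intermediate
26 | triethyl{[(3R,4S,5E)-6-iodo-4-methylhept-5-en-3-yl]oxy}silane | CC[C@@H](O[Si](CC)(CC)CC)[C@@H](C)/C=C(\C)I | intermediate
27 | [(2Z,4S,5R)-4-methyl-5-(triethylsilyloxy)hept-2-en-2-yl]lithium, alkene geometry as in 26 (not isolated) | CC[C@@H](O[Si](CC)(CC)CC)[C@@H](C)/C=C(\C)[Li] | intermediate
28 | dichloro[(2E,4S,5R)-4-methyl-5-(triethylsilyloxy)hept-2-en-2-yl]cerium (not isolated) | CC[C@@H](O[Si](CC)(CC)CC)[C@@H](C)/C=C(\C)[Ce](Cl)Cl | intermediate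
29 | tertiary dienol from 1,2-addition of 28 to the ring carbonyl of 16, both carbinol epimers, quaternary centre as in 16 (not isolated) | CC[C@@H](O[Si](CC)(CC)CC)[C@@H](C)/C=C(\C)C1(O)C(C)=C(OC)C(C)=C[C@]1(C)c1oc(OC)c(C)c(=O)c1C | intermediate
30 | 2-[(1S)-2-[(2E,4S,5R)-5-hydroxy-4-methylhept-2-en-2-yl]-1,3,5-trimethyl-4-oxocyclohexa-2,5-dien-1-yl]-6-methoxy-3,5-dimethyl-4H-pyran-4-one | CC[C@@H](O)[C@@H](C)/C=C(\C)C1=C(C)C(=O)C(C)=C[C@]1(C)c1oc(OC)c(C)c(=O)c1C | intermediate
31 | 2-methoxy-3,5-dimethyl-6-[(1S)-1,3,5-trimethyl-2-[(2E,4S)-4-methyl-5-oxohept-2-en-2-yl]-4-oxocyclohexa-2,5-dien-1-yl]-4H-pyran-4-one (CNP0276209.1) | CCC(=O)[C@@H](C)/C=C(\C)C1=C(C)C(=O)C(C)=C[C@]1(C)c1oc(OC)c(C)c(=O)c1C | target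

**Count**

Total steps: 16. Longest linear sequence: 8 steps (1 → 9 → 10 → 11 → 13 → 15 → 16 → 30 → 31; steps 4, 5, 6, 7, 8, 9, 15, 16).

**Steps most likely to fail, with fallbacks**

Step 9. The acyclic palladium enolate may be discriminated poorly between its two faces, or the dienylpalladium may be diverted by O-alkenylation or by β-hydride loss from the α-methyl group. Fallback: the ring is closed without metal and the configuration is secured by resolution. Setting out from 15, K2CO3 in MeOH at 0 °C cleaves the enol triflate to the keto aldehyde (3E)-3-methoxy-6-(6-methoxy-3,5-dimethyl-4-oxo-4H-pyran-2-yl)-2,4-dimethyl-5-oxohept-3-enal F1. Piperidinium acetate in toluene at 60 °C should then effect the classical intramolecular aldol condensation of this 1,5-keto aldehyde (ketone α-carbon onto the aldehyde, then vinylogous dehydration). This forms the same ring bond and gives the racemic dienone, that is 16 together with its (6S)-enantiomer F2. Preparative chromatography on a chiral stationary phase returns the route to 16.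

Step 7. The amide may attack C-6 of the pyranone instead of the lactone carbonyl, or the dienolate may rotate before sulfonylation so that the triflate ends trans to the methoxy-bearing carbon and can no longer reach the ketone after oxidative addition. Fallback: the dienyl electrophile is built in the open chain with the Z geometry fixed by carbometalation. Setting out from 2: prop-2-yn-1-ol is converted by CuI-catalysed anti-addition of MeMgBr and iodinolysis into (Z)-3-iodo-2-methylprop-2-en-1-ol F3, which MnO2 oxidises to (Z)-3-iodo-2-methylprop-2-enal F4. The lithium enolate of 2 (LiN(i-Pr)2, THF, −78 °C) adds to F4 to give (4Z)-3-hydroxy-5-iodo-N-methoxy-N,2,4-trimethylpent-4-enamide F5, and Dess–Martin oxidation gives (4Z)-5-iodo-N-methoxy-N,2,4-trimethyl-3-oxopent-4-enamide F6. O-Methylation of its enolate (K2CO3, Me2SO4, DMF) gives (2E,4Z)-5-iodo-N,3-dimethoxy-N,2,4-trimethylpenta-2,4-dienamide F7, the iodo analogue of 13; the 2E isomer is separated or reached by equilibration of the push–pull alkene. Acylation of lithiated 6 as in step 8 gives (4E,6Z)-7-iodo-5-methoxy-2-(6-methoxy-3,5-dimethyl-4-oxo-4H-pyran-2-yl)-4,6-dimethylhepta-4,6-dien-3-one F8, and the ring closure of step 9 applied to F8 returns the route to 16.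

Step 8. The hindered carbanion may be acylated only sluggishly by the electron-rich unsaturated amide, or may attack the sulfonyl group or the methoxy-bearing β-carbon instead. Fallback: the carbon–carbon bond is made by aldol addition and the ketone by oxidation. Setting out from 13, i-Bu2AlH (THF, −78 °C) reduces the Weinreb amide to the aldehyde (1Z,3E)-3-methoxy-2,4-dimethyl-5-oxopenta-1,3-dien-1-yl trifluoromethanesulfonate F9. Lithiated 6 adds to F9 to give (1Z,3E)-5-hydroxy-3-methoxy-6-(6-methoxy-3,5-dimethyl-4-oxo-4H-pyran-2-yl)-2,4-dimethylhepta-1,3-dien-1-yl trifluoromethanesulfonate F10 as a mixture of diastereomers, and Dess–Martin oxidation returns the route to 15.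

**Further compounds**

F1 | step 9 | (3E)-3-methoxy-6-(6-methoxy-3,5-dimethyl-4-oxo-4H-pyran-2-yl)-2,4-dimethyl-5-oxohept-3-enal | O=CC(C)/C(OC)=C(C)\C(=O)C(C)c1oc(OC)c(C)c(=O)c1C
F2 | step 9 | (6S)-3-methoxy-6-(6-methoxy-3,5-dimethyl-4-oxo-4H-pyran-2-yl)-2,4,6-trimethylcyclohexa-2,4-dien-1-one | O=C1C(C)=C(OC)C(C)=C[C@@]1(C)c1oc(OC)c(C)c(=O)c1C
F3 | step 7 | (Z)-3-iodo-2-methylprop-2-en-1-ol | C/C(CO)=C/I
F4 | step 7 | (Z)-3-iodo-2-methylprop-2-enal | C/C(C=O)=C/I
F5 | step 7 | (4Z)-3-hydroxy-5-iodo-N-methoxy-N,2,4-trimethylpent-4-enamide | CON(C)C(=O)C(C)C(O)/C(C)=C\I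
F6 | step 7 | (4Z)-5-iodo-N-methoxy-N,2,4-trimethyl-3-oxopent-4-enamide | CON(C)C(=O)C(C)C(=O)/C(C)=C\I
F7 | step 7 | (2E,4Z)-5-iodo-N,3-dimethoxy-N,2,4-trimethylpenta-2,4-dienamide | CON(C)C(=O)/C(C)=C(OC)\C(C)=C/I
F8 | step 7 | (4E,6Z)-7-iodo-5-methoxy-2-(6-methoxy-3,5-dimethyl-4-oxo-4H-pyran-2-yl)-4,6-dimethylhepta-4,6-dien-3-one | COc1oc(C(C)C(=O)/C(C)=C(OC)\C(C)=C/I)c(C)c(=O)c1C
F9 | step 8 | (1Z,3E)-3-methoxy-2,4-dimethyl-5-oxopenta-1,3-dien-1-yl trifluoromethanesulfonate | O=C/C(C)=C(OC)\C(C)=C/OS(=O)(=O)C(F)(F)F
F10 | step 8 | (1Z,3E)-5-hydroxy-3-methoxy-6-(6-methoxy-3,5-dimethyl-4-oxo-4H-pyran-2-yl)-2,4-dimethylhepta-1,3-dien-1-yl trifluoromethanesulfonate | COc1oc(C(C)C(O)/C(C)=C(OC)\C(C)=C/OS(=O)(=O)C(F)(F)F)c(C)c(=O)c1C
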